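**Plan**

1. Hardest feature: an unsymmetrical diaryl ether (ring A: 3‑OMe, 4‑OAr; ring B: 3‑OAr, 4‑OH) that carries two identical 3‑(2,4‑dihydroxyphenyl)‑3‑oxopropyl arms, so that only one of six phenolic oxygens is methylated.
2. Retrosynthesis: cut both aryl–C(=O) bonds (each ketone carbon to C1' of its 2,4‑dihydroxyphenyl ring) instead of the Cα–Cβ aldol bonds; then cut both ring–chain C=C bonds back to formyl groups; last cut the ring A C4–O ether bond.
3. Forward: 1 + 2 → 3 (SNAr sets the ether; the benzyl ether of 2 fixes its regiochemistry); 3 + 2 × 4 → 5 → 6 (both C3 acid chains at once); 6 → 7 (one hydrogenation saturates both chains and frees the ring B phenol); 7 + 2 × 8 → 9.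
4. Enabling feature: in each arm the C=O carbon sits on the ring carbon that is ortho to one OH and para to the other OH of a 1,3‑dihydroxybenzene ring (C4 of resorcinol), its most nucleophilic position, and the two arms are identical. Free resorcinol can therefore be C‑acylated twice by one diacid in a single three‑component operation, with no protecting group on the four terminal hydroxyls and no later redox adjustment.
5. Stereochemistry (remark): the target has no stereocentre and no stereogenic double bond and is achiral, so no enantiocontrol is needed; the E alkenes of 6 are erased in step 3.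

Key step: step 4

**Step 1**
Reactants: 1 4‑fluoro‑3‑methoxybenzaldehyde; 2 4‑(benzyloxy)‑3‑hydroxybenzaldehyde
Product: 3 4‑[2‑(benzyloxy)‑5‑formylphenoxy]‑3‑methoxybenzaldehyde
Conditions: K2CO3 (1.5 equiv), DMF, 120 °C, N2
Reagents that add atoms: none
Why: Nucleophilic aromatic substitution (SNAr, addition–elimination) in which the phenoxide of 2 adds to C4 of 1, the para formyl group stabilises the Meisenheimer intermediate and fluoride leaves; only the 3‑OH of 2 is free, so the ether can only form as ring A C4–O–C3 ring B.

**Step 2**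
Reactants: 3 4‑[2‑(benzyloxy)‑5‑formylphenoxy]‑3‑methoxybenzaldehyde; 4 malonic acid
Product: 6 (2E)‑3‑[4‑[2‑(benzyloxy)‑5‑[(E)‑2‑carboxyethenyl]phenoxy]‑3‑methoxyphenyl]prop‑2‑enoic acid, via bis(arylidenemalonic acid) 5 (not isolated)
Conditions: malonic acid (5 equiv), piperidine (0.2 equiv), pyridine, 80 then 115 °C
Reagents that add atoms: malonic acid 4, OC(=O)CC(=O)O
Why: Twofold Knoevenagel condensation in the Doebner modification, in which each alkoxybenzaldehyde condenses with malonic acid and the arylidenemalonic acid loses CO2 in hot pyridine to give the E‑cinnamic acid.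

**Step 3**
Reactants: 6 (2E)‑3‑[4‑[2‑(benzyloxy)‑5‑[(E)‑2‑carboxyethenyl]phenoxy]‑3‑methoxyphenyl]prop‑2‑enoic acid
Product: 7 3‑[4‑[5‑(2‑carboxyethyl)‑2‑hydroxyphenoxy]‑3‑methoxyphenyl]propanoic acid
Conditions: H2 (1 atm), 10% Pd/C, THF–MeOH, rt
Reagents that add atoms: none
Why: Heterogeneous catalytic hydrogenation should saturate both cinnamic C=C bonds, and hydrogenolysis on the same catalyst should cleave the benzyl aryl ether, while the diaryl ether, the methyl ether and the carboxylic acids are inert.

**Step 4**
Reactants: 7 3‑[4‑[5‑(2‑carboxyethyl)‑2‑hydroxyphenoxy]‑3‑methoxyphenyl]propanoic acid; 8 resorcinol (benzene‑1,3‑diol)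
Product: 9 verbenachalcone
Conditions: resorcinol (6 equiv), BF3·OEt2 (as solvent), 85 °C, Ar; then aq. NaOAc
Reagents that add atoms: resorcinol 8, Oc1cccc(O)c1
Why: BF3 coordinates each carboxyl group of 7 and makes it an acylium‑type electrophile that is attacked by C4 of resorcinol, and loss of water gives the aryl ketone, so that two such events on one molecule of 7 join three components into 9. The closest known reaction type is the Nencki/Friedel–Crafts C‑acylation of resorcinol with 3‑arylpropanoic acids in BF3·OEt2, the usual entry to 2',4'‑dihydroxydihydrochalcones. No ring is closed and no stereocentre is formed. The step needs site selectivity on resorcinol, which is secured because C4 (= C6) is ortho to one OH and para to the other without being flanked by both as C2 is, and because the new carbonyl group, hydrogen‑bonded to the ortho OH, deactivates that ring against a second acylation. It also needs chemoselectivity for resorcinol over the two rings of 7, which the large excess of the far more electron‑rich resorcinol should secure, so that intermolecular acylation outruns indanone closure onto C6 of the methoxy ring and acylation of the ring B phenol. The aryl methyl ether and the diaryl ether are not cleaved by BF3·OEt2 at this temperature, so the single O‑methyl group stays where step 1 placed it.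

**Compound list**

1 | 4‑fluoro‑3‑methoxybenzaldehyde | COc1cc(C=O)ccc1F | starting material
2 | 4‑(benzyloxy)‑3‑hydroxybenzaldehyde | O=Cc1ccc(OCc2ccccc2)c(O)c1 | starting material
3 | 4‑[2‑(benzyloxy)‑5‑formylphenoxy]‑3‑methoxybenzaldehyde | COc1cc(C=O)ccc1Oc1cc(C=O)ccc1OCc1ccccc1 | intermediate
4 | malonic acid | OC(=O)CC(=O)O | starting material
5 | 2‑[[4‑[2‑(benzyloxy)‑5‑(2,2‑dicarboxyethenyl)phenoxy]‑3‑methoxyphenyl]methylidene]propanedioic acid, the bis(arylidenemalonic acid) | COc1cc(C=C(C(=O)O)C(=O)O)ccc1Oc1cc(C=C(C(=O)O)C(=O)O)ccc1OCc1ccccc1 | intermediate (not isolated)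
6 | (2E)‑3‑[4‑[2‑(benzyloxy)‑5‑[(E)‑2‑carboxyethenyl]phenoxy]‑3‑methoxyphenyl]prop‑2‑enoic acid | COc1cc(/C=C/C(=O)O)ccc1Oc1cc(/C=C/C(=O)O)ccc1OCc1ccccc1 | intermediate
7 | 3‑[4‑[5‑(2‑carboxyethyl)‑2‑hydroxyphenoxy]‑3‑methoxyphenyl]propanoic acid | COc1cc(CCC(=O)O)ccc1Oc1cc(CCC(=O)O)ccc1O | intermediate
8 | resorcinol (benzene‑1,3‑diol) | Oc1cccc(O)c1 | starting material
9 | verbenachalcone, 1‑(2,4‑dihydroxyphenyl)‑3‑[4‑[5‑[3‑(2,4‑dihydroxyphenyl)‑3‑oxopropyl]‑2‑hydroxyphenoxy]‑3‑methoxyphenyl]propan‑1‑one | COc1cc(CCC(=O)c2ccc(O)cc2O)ccc1Oc1cc(CCC(=O)c2ccc(O)cc2O)ccc1O | target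

**Totals**

Total step count: 4. Longest linear sequence: 4 steps (1 or 2 → 3 → 6 → 7 → 9).

**Steps most likely to fail**

Step 4 (key step). The risk is that intramolecular acylation of the methoxy ring (indanone closure onto C6, para to OMe) or O‑acylation and oligomerisation through the ring B phenol competes with the intermolecular C‑acylation, or that the second arm is acylated incompletely. The fallback sets out from 3 and comes back to the route at 9. It forms the Cα–Cβ bonds instead of the aryl–C(=O) bonds. Twofold Claisen–Schmidt condensation of 3 with commercial 1‑[2,4‑bis(benzyloxy)phenyl]ethan‑1‑one (KOH, EtOH–THF, rt) should give the pentabenzyl bis‑chalcone F1. Hydrogenation of F1 (H2, Pd/C, EtOAc–THF, rt, stopped after the calculated uptake) should saturate both enones and cleave all five benzyl ethers to give 9.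

Step 1. The risk is slow Meisenheimer addition to a fluoroarene that is deactivated and hindered by its ortho methoxy group, so that base‑induced disproportionation or condensation of the two aldehydes takes over at the temperature required. The fallback sets out from 2 and comes back at 3. It replaces the uncatalysed substitution by a copper‑catalysed Ullmann‑type C–O coupling of 2 with commercial 4‑bromo‑3‑methoxybenzaldehyde (CuI 10 mol %, picolinic acid 20 mol %, K3PO4, DMSO, 90 °C), which does not depend on the electrophilicity of the arene. This fallback makes no new compound (F0).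

Step 2. The risk is that the twofold condensation stalls after the first aldehyde has reacted, because the mono‑acid separates from the medium, and that mixed mono‑ and bis‑condensed acids then prove hard to purify. The fallback sets out from 3 and comes back at 7, bypassing 5, 6 and step 3, and runs through neutral, soluble esters. Twofold Wittig olefination of 3 with ethyl (triphenylphosphoranylidene)acetate (toluene, 80 °C) should give the diethyl (E,E)‑bis‑cinnamate F2. Hydrogenation (H2, Pd/C, EtOAc, rt) should saturate both alkenes and cleave the benzyl ether to give the diester phenol F3. Saponification (LiOH, THF–H2O, rt; then HCl) should give 7.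

**Further compounds**

F1 | step 4 | (E)‑1‑[2,4‑bis(benzyloxy)phenyl]‑3‑[4‑[2‑(benzyloxy)‑5‑[(E)‑3‑[2,4‑bis(benzyloxy)phenyl]‑3‑oxoprop‑1‑enyl]phenoxy]‑3‑methoxyphenyl]prop‑2‑en‑1‑one | COc1cc(/C=C/C(=O)c2ccc(OCc3ccccc3)cc2OCc2ccccc2)ccc1Oc1cc(/C=C/C(=O)c2ccc(OCc3ccccc3)cc2OCc2ccccc2)ccc1OCc1ccccc1
F0 | step 1 | none | none
F2 | step 2 | ethyl (2E)‑3‑[4‑[2‑(benzyloxy)‑5‑[(E)‑3‑ethoxy‑3‑oxoprop‑1‑enyl]phenoxy]‑3‑methoxyphenyl]prop‑2‑enoate | COc1cc(/C=C/C(=O)OCC)ccc1Oc1cc(/C=C/C(=O)OCC)ccc1OCc1ccccc1
F3 | step 2 | ethyl 3‑[4‑[5‑(3‑ethoxy‑3‑oxopropyl)‑2‑hydroxyphenoxy]‑3‑methoxyphenyl]propanoate | COc1cc(CCC(=O)OCC)ccc1Oc1cc(CCC(=O)OCC)ccc1O
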